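## Retrosynthetic overview

1. Integracin B ⇒ global O-debenzylation of a tetrabenzyl ether; the ester C–O bond ⇒ Mitsunobu coupling (inversion) of a 2,4-bis(benzyloxy)-6-(hept-6-enyl)benzoic acid with the (S)-carbinol of the resorcinol half.
2. Each carbinol carbon and its C7–C8 bond ⇒ a primary alkylborane (9-BBN adduct of a terminal alkene) plus sparteine-lithiated butyl carbamate. This is a chiral α-oxyalkyl carbanion, nucleophilic at a carbon that is electrophilic in butanal; two carbon nucleophiles (C–Li and C–B) are joined by a 1,2-metallate shift, then oxidised.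
3. This coupling is run twice: early with (+)-sparteine for the carbinol that becomes the ester, and as the last C–C bond on the complete ester with (−)-sparteine, so the free (R)-alcohol never needs protection.
4. Both halves ⇒ one alkene, 1,3-bis(benzyloxy)-5-(hept-6-enyl)benzene (benzyl bromide + hexenyl Grignard); the carboxyl carbon ⇒ Vilsmeier–Haack formylation, then Pinnick oxidation.
5. No ring is formed: both benzene rings are bought intact in 3,5-bis(benzyloxy)benzyl bromide.

Assumption: the SMILES is read as (R) at both carbinol carbons, and both (+)- and (−)-sparteine are bought.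

## Route

Step 1
Reactants: 1 butan-1-ol; 2 N,N-diisopropylcarbamoyl chloride
Product: 3 butyl N,N-diisopropylcarbamate
Conditions: Et3N, CH2Cl2, reflux, 24 h
Reagents that add atoms: none
Why: Nucleophilic acyl substitution (O-carbamoylation) of a primary alcohol installs the group that later directs α-lithiation, stabilises the carbanion and serves as the leaving group.

Step 2
Reactants: 4 6-bromohex-1-ene; 5 3,5-bis(benzyloxy)benzyl bromide
Product: 7 1,3-bis(benzyloxy)-5-(hept-6-en-1-yl)benzene, via hex-5-enyl Grignard reagent 6 (not isolated)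
Conditions: 4, Mg, THF, rt → 40 °C; then 5, Li2CuCl4 (3 mol %), THF, −20 °C → rt
Reagents that add atoms: none
Why: Kochi-type copper-catalysed Grignard cross-coupling of a primary alkylmagnesium bromide with a reactive benzylic bromide gives the C7 chain, the terminal alkene and benzyl ethers being inert.

Step 3
Reactants: 7 1,3-bis(benzyloxy)-5-(hept-6-en-1-yl)benzene; 3 butyl N,N-diisopropylcarbamate
Product: 12 (S)-11-[3,5-bis(benzyloxy)phenyl]undecan-4-ol, via alkylborane 8 (not isolated), via lithiated carbamate 9 (not isolated), via boronate complex 10 (not isolated), via secondary borane 11 (not isolated)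
Conditions: (a) 7, 9-BBN (1.1 equiv), THF, 0 °C → rt, 4 h; (b) 3 (1.3 equiv), s-BuLi (1.25 equiv), (+)-sparteine (1.3 equiv), Et2O, −78 °C, 5 h; (c) add (a) to (b), −78 °C, 1 h, then rt, 2 h; (d) 2 M NaOH, 30% H2O2, 0 °C → rt
Reagents that add atoms: hydrogen peroxide, OO
Why: Anti-Markovnikov hydroboration followed by Hoppe asymmetric deprotonation and lithiation–borylation: s-BuLi/(+)-sparteine removes the pro-R α-proton of 3 to give the configurationally stable α-oxyalkyl carbanion 9 (the alcohol-level counterpart of an acyl anion), which adds to the boron of 8 with retention; the stereospecific 1,2-metallate shift of the primary alkyl group (inversion at carbon, carbamate expelled) and oxidation with retention then give the (S)-carbinol and the C7–C8 bond.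

Step 4
Reactants: 7 1,3-bis(benzyloxy)-5-(hept-6-en-1-yl)benzene
Product: 14 2,4-bis(benzyloxy)-6-(hept-6-en-1-yl)benzaldehyde, via iminium salt 13 (not isolated)
Conditions: POCl3 (1.3 equiv), DMF, 0 → 70 °C; then ice/H2O, rt
Reagents that add atoms: N,N-dimethylformamide, CN(C)C=O; water, O
Why: Vilsmeier–Haack formylation attacks the ring position ortho to the alkyl chain and para to one benzyloxy group, because the site flanked by both benzyloxy groups is more hindered, and the isolated alkene does not react with the chloroiminium ion.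

Step 5
Reactants: 14 2,4-bis(benzyloxy)-6-(hept-6-en-1-yl)benzaldehyde
Product: 15 2,4-bis(benzyloxy)-6-(hept-6-en-1-yl)benzoic acid
Conditions: NaClO2, NaH2PO4, 2-methyl-2-butene (20 equiv), t-BuOH/THF/H2O, 0 °C → rt
Reagents that add atoms: sodium chlorite NaClO2, [Na+].[O-]Cl=O
Why: Pinnick oxidation converts the aldehyde to the acid under buffered conditions, the large excess of 2-methyl-2-butene trapping HOCl before it can chlorinate the electron-rich ring or the terminal alkene.

Step 6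
Reactants: 15 2,4-bis(benzyloxy)-6-(hept-6-en-1-yl)benzoic acid; 12 (S)-11-[3,5-bis(benzyloxy)phenyl]undecan-4-ol
Product: 17 (R)-11-[3,5-bis(benzyloxy)phenyl]undecan-4-yl 2,4-bis(benzyloxy)-6-(hept-6-en-1-yl)benzoate, via alkoxyphosphonium carboxylate 16 (not isolated)
Conditions: 15 (1.2 equiv), PPh3 (1.5 equiv), DIAD (1.5 equiv), THF, 0 °C → rt
Reagents that add atoms: none
Why: In the Mitsunobu esterification the di-ortho-substituted acid acts only as a carboxylate nucleophile in an SN2 displacement of the oxyphosphonium, so shielding of its carbonyl does not matter and the (S)-carbinol is inverted to the (R)-ester.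

Step 7
Reactants: 17 (R)-11-[3,5-bis(benzyloxy)phenyl]undecan-4-yl 2,4-bis(benzyloxy)-6-(hept-6-en-1-yl)benzoate; 3 butyl N,N-diisopropylcarbamate
Product: 22 (R)-11-[3,5-bis(benzyloxy)phenyl]undecan-4-yl 2,4-bis(benzyloxy)-6-[(R)-8-hydroxyundecyl]benzoate, via alkylborane 18 (not isolated), via lithiated carbamate 19 (not isolated), via boronate complex 20 (not isolated), via secondary borane 21 (not isolated)
Conditions: (a) 17, 9-BBN (1.1 equiv), THF, rt, 6 h; (b) 3 (1.2 equiv), s-BuLi (1.15 equiv), (−)-sparteine (1.2 equiv), Et2O, −78 °C, 5 h; (c) add (a) to (b), −78 °C, 1 h, then rt, 2 h; (d) 2 M NaOH, 30% H2O2, 0 °C → rt, 2 h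
Reagents that add atoms: hydrogen peroxide, OO
Why: The same hydroboration and Hoppe lithiation–borylation sequence, now with (−)-sparteine (pro-S deprotonation, retention at boron, inversion in the 1,2-metallate shift, retention on oxidation), gives the free (R)-carbinol; it should be chemoselective because a trialkylborane captures the hindered organolithium at −78 °C far faster than the di-ortho-substituted secondary benzoate can, no free s-BuLi is present, and 9-BBN does not reduce esters.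

Step 8
Reactants: 22 (R)-11-[3,5-bis(benzyloxy)phenyl]undecan-4-yl 2,4-bis(benzyloxy)-6-[(R)-8-hydroxyundecyl]benzoate
Product: 23 integracin B
Conditions: H2 (1 atm), 10% Pd/C, EtOAc/MeOH, rt
Reagents that add atoms: none
Why: Catalytic hydrogenolysis cleaves the four aryl benzyl ethers, while the non-benzylic secondary alkyl ester, the secondary alcohol and both stereocentres are untouched.

## Compound list

1 | butan-1-ol | CCCCO | starting material
2 | N,N-diisopropylcarbamoyl chloride | CC(C)N(C(C)C)C(=O)Cl | starting material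
3 | butyl N,N-diisopropylcarbamate | CCCCOC(=O)N(C(C)C)C(C)C | intermediate
4 | 6-bromohex-1-ene | C=CCCCCBr | starting material
5 | 3,5-bis(benzyloxy)benzyl bromide | BrCc1cc(OCc2ccccc2)cc(OCc2ccccc2)c1 | starting material
6 | hex-5-en-1-ylmagnesium bromide | C=CCCCC[Mg]Br | intermediate
7 | 1,3-bis(benzyloxy)-5-(hept-6-en-1-yl)benzene | C=CCCCCCc1cc(OCc2ccccc2)cc(OCc2ccccc2)c1 | intermediate
8 | 9-{7-[3,5-bis(benzyloxy)phenyl]heptyl}-9-borabicyclo[3.3.1]nonane | C1CC2CCCC(C1)B2CCCCCCCc1cc(OCc2ccccc2)cc(OCc2ccccc2)c1 | intermediate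
9 | (R)-1-lithiobutyl N,N-diisopropylcarbamate ((+)-sparteine complex; ligand not drawn) | CCC[C@@H]([Li])OC(=O)N(C(C)C)C(C)C | intermediate
10 | lithium boronate complex: 9-{7-[3,5-bis(benzyloxy)phenyl]heptyl}-9-{(R)-1-[(diisopropylcarbamoyl)oxy]butyl}-9-boranuidabicyclo[3.3.1]nonane, lithium salt | CCC[C@@H]([B-]1(CCCCCCCc2cc(OCc3ccccc3)cc(OCc3ccccc3)c2)C2CCCC1CCC2)OC(=O)N(C(C)C)C(C)C.[Li+] | intermediate
11 | 9-{(S)-11-[3,5-bis(benzyloxy)phenyl]undecan-4-yl}-9-borabicyclo[3.3.1]nonane | CCC[C@H](B1C2CCCC1CCC2)CCCCCCCc1cc(OCc2ccccc2)cc(OCc2ccccc2)c1 | intermediate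
12 | (S)-11-[3,5-bis(benzyloxy)phenyl]undecan-4-ol | CCC[C@H](O)CCCCCCCc1cc(OCc2ccccc2)cc(OCc2ccccc2)c1 | intermediate
13 | [2,4-bis(benzyloxy)-6-(hept-6-en-1-yl)benzylidene]dimethylammonium chloride | C=CCCCCCc1cc(OCc2ccccc2)cc(OCc2ccccc2)c1C=[N+](C)C.[Cl-] | intermediate
14 | 2,4-bis(benzyloxy)-6-(hept-6-en-1-yl)benzaldehyde | C=CCCCCCc1cc(OCc2ccccc2)cc(OCc2ccccc2)c1C=O | intermediate
15 | 2,4-bis(benzyloxy)-6-(hept-6-en-1-yl)benzoic acid | C=CCCCCCc1cc(OCc2ccccc2)cc(OCc2ccccc2)c1C(=O)O | intermediate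
16 | {[(S)-11-[3,5-bis(benzyloxy)phenyl]undecan-4-yl]oxy}triphenylphosphonium 2,4-bis(benzyloxy)-6-(hept-6-en-1-yl)benzoate | CCC[C@H](O[P+](c1ccccc1)(c1ccccc1)c1ccccc1)CCCCCCCc1cc(OCc2ccccc2)cc(OCc2ccccc2)c1.C=CCCCCCc1cc(OCc2ccccc2)cc(OCc2ccccc2)c1C(=O)[O-] | intermediate
17 | (R)-11-[3,5-bis(benzyloxy)phenyl]undecan-4-yl 2,4-bis(benzyloxy)-6-(hept-6-en-1-yl)benzoate | C=CCCCCCc1cc(OCc2ccccc2)cc(OCc2ccccc2)c1C(=O)O[C@H](CCC)CCCCCCCc1cc(OCc2ccccc2)cc(OCc2ccccc2)c1 | intermediate
18 | (R)-11-[3,5-bis(benzyloxy)phenyl]undecan-4-yl 2,4-bis(benzyloxy)-6-[7-(9-borabicyclo[3.3.1]nonan-9-yl)heptyl]benzoate | C1CC2CCCC(C1)B2CCCCCCCc1cc(OCc2ccccc2)cc(OCc2ccccc2)c1C(=O)O[C@H](CCC)CCCCCCCc1cc(OCc2ccccc2)cc(OCc2ccccc2)c1 | intermediate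
19 | (S)-1-lithiobutyl N,N-diisopropylcarbamate ((−)-sparteine complex; ligand not drawn) | CCC[C@H]([Li])OC(=O)N(C(C)C)C(C)C | intermediate
20 | lithium boronate complex formed from 18 and 19 (boron bears the (S)-1-[(diisopropylcarbamoyl)oxy]butyl group) | CCC[C@H]([B-]1(CCCCCCCc2cc(OCc3ccccc3)cc(OCc3ccccc3)c2C(=O)O[C@H](CCC)CCCCCCCc2cc(OCc3ccccc3)cc(OCc3ccccc3)c2)C2CCCC1CCC2)OC(=O)N(C(C)C)C(C)C.[Li+] | intermediate
21 | (R)-11-[3,5-bis(benzyloxy)phenyl]undecan-4-yl 2,4-bis(benzyloxy)-6-[(R)-8-(9-borabicyclo[3.3.1]nonan-9-yl)undecyl]benzoate | CCC[C@@H](B1C2CCCC1CCC2)CCCCCCCc1cc(OCc2ccccc2)cc(OCc2ccccc2)c1C(=O)O[C@H](CCC)CCCCCCCc1cc(OCc2ccccc2)cc(OCc2ccccc2)c1 | intermediate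
22 | (R)-11-[3,5-bis(benzyloxy)phenyl]undecan-4-yl 2,4-bis(benzyloxy)-6-[(R)-8-hydroxyundecyl]benzoate | CCC[C@@H](O)CCCCCCCc1cc(OCc2ccccc2)cc(OCc2ccccc2)c1C(=O)O[C@H](CCC)CCCCCCCc1cc(OCc2ccccc2)cc(OCc2ccccc2)c1 | intermediate
23 | integracin B, (R)-11-(3,5-dihydroxyphenyl)undecan-4-yl 2,4-dihydroxy-6-[(R)-8-hydroxyundecyl]benzoate | CCC[C@@H](O)CCCCCCCc1cc(O)cc(O)c1C(=O)O[C@H](CCC)CCCCCCCc1cc(O)cc(O)c1 | target

## Step count and risks

Total steps: 8. Longest linear sequence: 6 (steps 2, 4, 5, 6, 7, 8).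

Each lithiation–borylation is expected to give about 97:3 er. The minor epimers carry remote stereocentres and cannot be removed later, so the enantiopurity of the two sparteine steps fixes the purity of the product.

The three steps most likely to fail:

First, step 7. The lithiated carbamate meets a substrate that carries an ester, a lateral benzylic position and four benzyl ethers, and the 9-BBN boronate must shift the primary chain and not a ring carbon. If this fails, the second carbinol is set before the ester exists; this fallback sets out from 7 and 3 and comes back to the route at 23. Alkene 7 is run through the procedure of step 3 with (−)-sparteine, so that alkylborane 8 and lithiated carbamate 19 give the lithium boronate complex F1. This rearranges to the (R)-configured secondary borane F2, which is oxidised to (R)-11-[3,5-bis(benzyloxy)phenyl]undecan-4-ol F3. NaH and BnBr in THF/DMF give the benzyl ether F4. POCl3/DMF gives, through the iminium chloride F5, the aldehyde F6, and NaClO2 oxidation gives the acid F7. Mitsunobu coupling of F7 with 12 passes through the alkoxyphosphonium carboxylate F8 to the pentabenzyl ester F9. H2 over Pd/C then removes all five benzyl groups and gives 23.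

Second, step 3. The borane route depends on selective migration of the exocyclic primary alkyl group of a B-alkyl-9-BBN and on the boronate not dissociating before it rearranges, which would lower the er. The fallback sets out from 7 and comes back at 12, using a boron partner that has no competing carbon group and can be purified. Hydroboration of 7 with pinacolborane and [Ir(cod)Cl]2/dppe in CH2Cl2 gives the pinacol boronic ester F10. Adding it to lithiated carbamate 9 at −78 °C gives the lithium boronate complex F11. MgBr2·OEt2 in MeOH/Et2O at reflux triggers the 1,2-shift to the secondary pinacol boronic ester F12, and NaOH/H2O2 gives 12.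

Third, step 6. Elimination of the activated secondary alcohol or acylation of the reduced azodicarboxylate can erode the Mitsunobu yield with this hindered acid. The fallback sets out from 12 and 15 and comes back at 17, separating activation from displacement. MsCl/Et3N in CH2Cl2 at 0 °C converts 12 with retention into the (S)-mesylate F13. Acid 15 and Cs2CO3 give the cesium carboxylate F14, which displaces the mesylate in DMF at 60 °C with inversion to give 17.

## Further compounds

F1 | step 7 | lithium boronate complex formed from 8 and 19 (boron bears the (S)-1-[(diisopropylcarbamoyl)oxy]butyl group) | CCC[C@H]([B-]1(CCCCCCCc2cc(OCc3ccccc3)cc(OCc3ccccc3)c2)C2CCCC1CCC2)OC(=O)N(C(C)C)C(C)C.[Li+]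
F2 | step 7 | 9-{(R)-11-[3,5-bis(benzyloxy)phenyl]undecan-4-yl}-9-borabicyclo[3.3.1]nonane | CCC[C@@H](B1C2CCCC1CCC2)CCCCCCCc1cc(OCc2ccccc2)cc(OCc2ccccc2)c1
F3 | step 7 | (R)-11-[3,5-bis(benzyloxy)phenyl]undecan-4-ol | CCC[C@@H](O)CCCCCCCc1cc(OCc2ccccc2)cc(OCc2ccccc2)c1
F4 | step 7 | 1,3-bis(benzyloxy)-5-[(R)-8-(benzyloxy)undecyl]benzene | CCC[C@@H](OCc1ccccc1)CCCCCCCc1cc(OCc2ccccc2)cc(OCc2ccccc2)c1
F5 | step 7 | {2,4-bis(benzyloxy)-6-[(R)-8-(benzyloxy)undecyl]benzylidene}dimethylammonium chloride | CCC[C@@H](OCc1ccccc1)CCCCCCCc1cc(OCc2ccccc2)cc(OCc2ccccc2)c1C=[N+](C)C.[Cl-]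
F6 | step 7 | 2,4-bis(benzyloxy)-6-[(R)-8-(benzyloxy)undecyl]benzaldehyde | CCC[C@@H](OCc1ccccc1)CCCCCCCc1cc(OCc2ccccc2)cc(OCc2ccccc2)c1C=O
F7 | step 7 | 2,4-bis(benzyloxy)-6-[(R)-8-(benzyloxy)undecyl]benzoic acid | CCC[C@@H](OCc1ccccc1)CCCCCCCc1cc(OCc2ccccc2)cc(OCc2ccccc2)c1C(=O)O
F8 | step 7 | {[(S)-11-[3,5-bis(benzyloxy)phenyl]undecan-4-yl]oxy}triphenylphosphonium 2,4-bis(benzyloxy)-6-[(R)-8-(benzyloxy)undecyl]benzoate | CCC[C@H](O[P+](c1ccccc1)(c1ccccc1)c1ccccc1)CCCCCCCc1cc(OCc2ccccc2)cc(OCc2ccccc2)c1.CCC[C@@H](OCc1ccccc1)CCCCCCCc1cc(OCc2ccccc2)cc(OCc2ccccc2)c1C(=O)[O-]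
F9 | step 7 | (R)-11-[3,5-bis(benzyloxy)phenyl]undecan-4-yl 2,4-bis(benzyloxy)-6-[(R)-8-(benzyloxy)undecyl]benzoate | CCC[C@@H](OCc1ccccc1)CCCCCCCc1cc(OCc2ccccc2)cc(OCc2ccccc2)c1C(=O)O[C@H](CCC)CCCCCCCc1cc(OCc2ccccc2)cc(OCc2ccccc2)c1
F10 | step 3 | 2-{7-[3,5-bis(benzyloxy)phenyl]heptyl}-4,4,5,5-tetramethyl-1,3,2-dioxaborolane | CC1(C)OB(CCCCCCCc2cc(OCc3ccccc3)cc(OCc3ccccc3)c2)OC1(C)C
F11 | step 3 | lithium boronate complex formed from F10 and 9 (boron bears the (R)-1-[(diisopropylcarbamoyl)oxy]butyl group) | CCC[C@@H]([B-]1(CCCCCCCc2cc(OCc3ccccc3)cc(OCc3ccccc3)c2)OC(C)(C)C(C)(C)O1)OC(=O)N(C(C)C)C(C)C.[Li+]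
F12 | step 3 | 2-{(S)-11-[3,5-bis(benzyloxy)phenyl]undecan-4-yl}-4,4,5,5-tetramethyl-1,3,2-dioxaborolane | CCC[C@H](B1OC(C)(C)C(C)(C)O1)CCCCCCCc1cc(OCc2ccccc2)cc(OCc2ccccc2)c1
F13 | step 6 | (S)-11-[3,5-bis(benzyloxy)phenyl]undecan-4-yl methanesulfonate | CCC[C@H](OS(C)(=O)=O)CCCCCCCc1cc(OCc2ccccc2)cc(OCc2ccccc2)c1
F14 | step 6 | cesium 2,4-bis(benzyloxy)-6-(hept-6-en-1-yl)benzoate | [Cs+].[O-]C(=O)c1c(CCCCCC=C)cc(OCc2ccccc2)cc1OCc1ccccc1
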